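**Plan**

- Retrosynthetic cuts, in order: (i) C6–C7, the bond from the fully substituted peroxy carbon to the dienyl chain, giving a cyclic peroxyketal and a vinylsilane; (ii) the two C–O bonds of the peroxide (O–C3, O–C6), giving a 6-oxo-2-enoate and H2O2; (iii) C4–C5.
- Enabling feature: C3 and C6, the carbons flanking the C4–C5 bond, are the two oxygen-bearing carbons of the 1,2-dioxane. With one oxygen of the O–O bridge left out, the ring becomes a 2-methoxyoxolane (C3–O–C6 ketal). In that ring, C4–C5 closure is a 5-exo radical cyclisation, and the C4 ethyl branch is the far end of a propenyl acceptor.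
- Forward: chiral allylic alcohol → bromoketal → oxolane (C4–C5) → ring unlocked to the keto-enoate (hydrolysis, E1cB) → re-closed with H2O2 as the 1,2-dioxane → dienyl chain joined at C6.
- Stereochemistry: the C3 carbinol (Brown allylation) relays to C4 in the radical closure and is then erased. C3 is reset trans to C4 by the oxa-Michael closure. C6 comes from axial attack on the cyclic peroxycarbenium ion. C10 and the C11 (E)-alkene come from Sharpless kinetic resolution plus Johnson–Claisen chirality transfer, and the C7 (E)-alkene from syn-carboalumination.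

Key step: step 4

Remark: positions are numbered as in the target (C1 = ester carbon, C3–C6 = ring carbons, C7–C14 = side chain). The ketal or peroxyketal carbon (future C6) of 6–9, 13 and 14 is formed as both epimers and becomes planar again in step 16, so it is drawn undefined. The B-allyl reagent of step 1 is taken as the commercial solution of the reagent derived from (+)-α-pinene.

**Step 1**
Reactants: 1 (E)-but-2-enal
Product: 3 (S,E)-hepta-1,5-dien-4-ol, via diisopinocampheylborinate 2 (not isolated)
Conditions: B-allyldiisopinocampheylborane [from (+)-α-pinene], Et2O, −78 °C; then NaOH, H2O2, 0 °C to rt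
Reagents that add atoms: B-allyldiisopinocampheylborane, C=CCB([C@@H]1C[C@@H]2C[C@H]([C@H]1C)C2(C)C)[C@@H]1C[C@@H]2C[C@H]([C@H]1C)C2(C)C
Why: Brown allylation through a chair-like six-membered transition state, in which the isopinocampheyl groups should direct the allyl group to the Si face of the aldehyde and so set the (S)-carbinol, the relay stereocentre at the future C3.

**Step 2**
Reactants: 4 methyl propanoate
Product: 5 2-methoxybut-1-ene
Conditions: Cp2TiMe2, toluene, 65 °C, dark; product distilled out
Reagents that add atoms: dimethyltitanocene, C[Ti](C)(C1C=CC=C1)C1C=CC=C1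
Why: Petasis methylenation of the ester carbonyl gives the terminal enol ether with no regiochemical ambiguity.

**Step 3**
Reactants: 3 (S,E)-hepta-1,5-dien-4-ol; 5 2-methoxybut-1-ene (excess)
Product: 6 (4S,5E)-4-[(1-bromo-2-methoxybutan-2-yl)oxy]hepta-1,5-diene
Conditions: NBS, CH2Cl2, −40 to 0 °C
Reagents that add atoms: N-bromosuccinimide, O=C1CCC(=O)N1Br
Why: Bromoketalisation (first half of the Ueno–Stork sequence): bromonium formation on the electron-rich enol ether and capture of the oxocarbenium ion by the alcohol, which the two less nucleophilic C=C bonds of 3 should not disturb.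

**Step 4**
Reactants: 6 (4S,5E)-4-[(1-bromo-2-methoxybutan-2-yl)oxy]hepta-1,5-diene
Product: 7 (2S,3R)-3,5-diethyl-5-methoxy-2-(prop-2-en-1-yl)oxolane
Conditions: Bu3SnH (slow addition), AIBN (cat.), benzene, 80 °C, high dilution
Reagents that add atoms: none
Why: The stannyl radical abstracts bromine to give the primary radical next to the ketal carbon, which adds to the inner carbon of the propenyl group; the resulting secondary radical is reduced by Bu3SnH, so that C4–C5 is formed and the CH(•)CH3 terminus becomes the ethyl branch (Ueno–Stork radical cyclisation). The closest precedent is the cyclisation of bromoacetals and bromoketals of secondary allylic alcohols to 2-alkoxyoxolanes. The oxolane ring closes in the 5-exo-trig mode. The new stereocentre (C4 of the target) is controlled by the carbinol centre: in the chair-like transition state the allyl substituent is pseudo-equatorial, which should place it trans to the new ethyl-bearing carbon and give (3R) in the oxolane. The step needs 5-exo attack on the propenyl group and not 6-exo attack on the allyl group, which the much faster 5-exo closure onto the nearer alkene should secure, and slow addition of the stannane keeps direct reduction of the first radical low.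

**Step 5**
Reactants: 7 (2S,3R)-3,5-diethyl-5-methoxy-2-(prop-2-en-1-yl)oxolane
Product: 9 methyl 2-[(2S,3R)-3,5-diethyl-5-methoxyoxolan-2-yl]acetate, via aldehyde 8 (not isolated)
Conditions: O3, NaOH, MeOH/CH2Cl2, −78 °C
Reagents that add atoms: ozone, [O-][O+]=O; methanol, CO
Why: Ozonolysis of the only C=C bond in methanolic NaOH, where the aldehyde (as hemiacetal anion) and the methoxy hydroperoxide from the carbonyl oxide are both oxidised to the methyl ester, while the ketal and both stereocentres are inert to the cold basic medium.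

**Step 6**
Reactants: 9 methyl 2-[(2S,3R)-3,5-diethyl-5-methoxyoxolan-2-yl]acetate
Product: 10 methyl (3S,4R)-4-ethyl-3-hydroxy-6-oxooctanoate
Conditions: PPTS (cat.), acetone/H2O, rt
Reagents that add atoms: water, O
Why: Mild acid hydrolysis of the mixed ketal through its oxocarbenium ion frees the C6 ketone and the C3 hydroxyl; the minor C4 epimer from step 4 should be separable here as a diastereomer, before C3 is erased.

**Step 7**
Reactants: 10 methyl (3S,4R)-4-ethyl-3-hydroxy-6-oxooctanoate
Product: 12 methyl (2E,4R)-4-ethyl-6-oxooct-2-enoate, via mesylate 11 (not isolated)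
Conditions: MsCl, Et3N, CH2Cl2, 0 °C; then DBU, 0 °C to rt
Reagents that add atoms: none
Why: Mesylation of the β-hydroxy ester and E1cB elimination should give the conjugated (E)-enoate, which erases the relay centre C3 and leaves C4 untouched.

**Step 8**
Reactants: 12 methyl (2E,4R)-4-ethyl-6-oxooct-2-enoate
Product: 13 methyl (2E,4R)-4-ethyl-6-hydroperoxy-6-methoxyoct-2-enoate
Conditions: urea·H2O2, Sc(OTf)3 (cat.), MeOH, rt
Reagents that add atoms: urea–hydrogen peroxide, OO.NC(N)=O; methanol, CO
Why: Lewis-acid-catalysed perketalisation adds methanol and H2O2 to the ketone to give the α-methoxy hydroperoxide, while the electron-poor enoate does not react with neutral H2O2.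

**Step 9**
Reactants: 13 methyl (2E,4R)-4-ethyl-6-hydroperoxy-6-methoxyoct-2-enoate
Product: 14 methyl 2-[(3S,4R)-4,6-diethyl-6-methoxy-1,2-dioxan-3-yl]acetate
Conditions: Et2NH (cat.), CF3CH2OH, rt
Reagents that add atoms: none
Why: Amine-catalysed intramolecular oxa-Michael addition of the hydroperoxide (6-exo-trig) closes the 1,2-dioxane; a chair-like transition state with the C4 ethyl group and the acceptor both equatorial, together with the reversibility of the addition, should favour the 3,4-trans product and set C3 as (S).

**Step 10**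
Reactants: 15 (E)-pent-2-enal
Product: 16 rac-(E)-hept-4-en-3-ol
Conditions: EtMgBr, THF, −78 to 0 °C; aq. NH4Cl
Reagents that add atoms: ethylmagnesium bromide, CC[Mg]Br
Why: 1,2-Addition of the Grignard reagent to the enal gives the racemic secondary allylic alcohol.

**Step 11**
Reactants: 16 rac-(E)-hept-4-en-3-ol
Product: 17 (R,E)-hept-4-en-3-ol
Conditions: Ti(OiPr)4 (cat.), L-(+)-diisopropyl tartrate, t-BuOOH (0.6 equiv), 4 Å sieves, CH2Cl2, −20 °C
Reagents that add atoms: none
Why: Sharpless kinetic resolution, in which the (S)-alcohol is epoxidised fast with the L-(+)-tartrate catalyst and the (R)-alcohol should be recovered in high enantiomeric purity.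

**Step 12**
Reactants: 17 (R,E)-hept-4-en-3-ol; 18 triethyl orthoacetate
Product: 20 ethyl (3R,4E)-3-ethylhept-4-enoate, via ketene acetal 19 (not isolated)
Conditions: EtCO2H (cat.), 140 °C, ethanol distilled off
Reagents that add atoms: none
Why: Johnson–Claisen rearrangement through a chair transition state with the ethyl group of the carbinol equatorial, which should give the (E)-alkene and transfer the carbinol chirality suprafacially to the new C–C bond, setting the (R)-centre that becomes C10.

**Step 13**
Reactants: 20 ethyl (3R,4E)-3-ethylhept-4-enoate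
Product: 22 (4R,5E)-4-ethyloct-5-en-1-yne, via aldehyde 21 (not isolated)
Conditions: i-Bu2AlH, CH2Cl2, −78 °C; then MeOH, K2CO3, dimethyl (1-diazo-2-oxopropyl)phosphonate, −78 °C to rt
Reagents that add atoms: dimethyl (1-diazo-2-oxopropyl)phosphonate, COP(=O)(OC)C(=[N+]=[N-])C(C)=O
Why: Partial reduction stops at the aluminium hemiacetal, and methanolic K2CO3 then releases the aldehyde and homologates it to the terminal alkyne (Ohira–Bestmann reaction); the stereocentre is β to the carbonyl and cannot epimerise.

**Step 14**
Reactants: 22 (4R,5E)-4-ethyloct-5-en-1-yne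
Product: 24 (1E,4R,5E)-4-ethyl-1-iodo-2-methylocta-1,5-diene, via alkenylalane 23 (not isolated)
Conditions: Me3Al, Cp2ZrCl2 (cat.), CH2Cl2, 0 °C to rt; then I2, THF, −30 to 0 °C
Reagents that add atoms: trimethylaluminium, C[Al](C)C; iodine, II
Why: Negishi zirconium-catalysed syn-carboalumination places the methyl group on the inner alkyne carbon, and iodinolysis of the C–Al bond with retention should give the (E)-iodoalkene, the internal alkene being unreactive.

**Step 15**
Reactants: 24 (1E,4R,5E)-4-ethyl-1-iodo-2-methylocta-1,5-diene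
Product: 26 [(1E,4R,5E)-4-ethyl-2-methylocta-1,5-dien-1-yl]trimethylsilane, via alkenyllithium 25 (not isolated)
Conditions: t-BuLi (2.1 equiv), Et2O, −78 °C; then Me3SiCl, −78 °C to rt
Reagents that add atoms: chlorotrimethylsilane, C[Si](C)(C)Cl
Why: Iodine–lithium exchange and silylation of the alkenyllithium both proceed with retention of the alkene geometry.

**Step 16**
Reactants: 14 methyl 2-[(3S,4R)-4,6-diethyl-6-methoxy-1,2-dioxan-3-yl]acetate; 26 [(1E,4R,5E)-4-ethyl-2-methylocta-1,5-dien-1-yl]trimethylsilane
Product: 27 methyl 2-[(3S,4R,6S)-4,6-diethyl-6-[(1E,4R,5E)-4-ethyl-2-methylocta-1,5-dien-1-yl]-1,2-dioxan-3-yl]acetate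
Conditions: SnCl4 (1.1 equiv), CH2Cl2, −78 °C
Reagents that add atoms: none
Why: Proposed new method: SnCl4 ionises the peroxyketal to the cyclic peroxycarbenium ion, and the vinylsilane attacks through its silicon-bearing carbon to give a tertiary, β-silyl-stabilised cation that loses the silyl group with retention of the (E)-geometry; the closest known reactions are the Hosomi–Sakurai-type allylation of peroxycarbenium ions from 3-alkoxy-1,2-dioxanes and the ipso-substitution of vinylsilanes by oxocarbenium ions; attack along the axial trajectory of the half-chair with the C3 and C4 substituents pseudo-equatorial should place the dienyl group cis to the acetate arm and trans to the C4 ethyl group, i.e. give (6S).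

**Compound list**

1 | (E)-but-2-enal | C/C=C/C=O | starting material
2 | (S,E)-hepta-1,5-dien-4-yl diisopinocampheylborinate | C/C=C/[C@H](CC=C)OB([C@@H]1C[C@@H]2C[C@H]([C@H]1C)C2(C)C)[C@@H]1C[C@@H]2C[C@H]([C@H]1C)C2(C)C | intermediate
3 | (S,E)-hepta-1,5-dien-4-ol | C/C=C/[C@H](CC=C)O | intermediate
4 | methyl propanoate | CCC(=O)OC | starting material
5 | 2-methoxybut-1-ene | CCC(=C)OC | intermediate
6 | (4S,5E)-4-[(1-bromo-2-methoxybutan-2-yl)oxy]hepta-1,5-diene (both ketal epimers) | C/C=C/[C@H](CC=C)OC(CC)(OC)CBr | intermediate
7 | (2S,3R)-3,5-diethyl-5-methoxy-2-(prop-2-en-1-yl)oxolane (both C5 epimers) | C=CC[C@@H]1OC(CC)(OC)C[C@H]1CC | intermediate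
8 | 2-[(2S,3R)-3,5-diethyl-5-methoxyoxolan-2-yl]acetaldehyde | O=CC[C@@H]1OC(CC)(OC)C[C@H]1CC | intermediate
9 | methyl 2-[(2S,3R)-3,5-diethyl-5-methoxyoxolan-2-yl]acetate | COC(=O)C[C@@H]1OC(CC)(OC)C[C@H]1CC | intermediate
10 | methyl (3S,4R)-4-ethyl-3-hydroxy-6-oxooctanoate | CCC(=O)C[C@@H](CC)[C@@H](O)CC(=O)OC | intermediate
11 | methyl (3S,4R)-4-ethyl-3-(methanesulfonyloxy)-6-oxooctanoate | CCC(=O)C[C@@H](CC)[C@@H](OS(C)(=O)=O)CC(=O)OC | intermediate
12 | methyl (2E,4R)-4-ethyl-6-oxooct-2-enoate | CCC(=O)C[C@@H](CC)/C=C/C(=O)OC | intermediate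
13 | methyl (2E,4R)-4-ethyl-6-hydroperoxy-6-methoxyoct-2-enoate (both C6 epimers) | CCC(OC)(OO)C[C@@H](CC)/C=C/C(=O)OC | intermediate
14 | methyl 2-[(3S,4R)-4,6-diethyl-6-methoxy-1,2-dioxan-3-yl]acetate (both C6 epimers) | COC1(CC)C[C@@H](CC)[C@H](CC(=O)OC)OO1 | intermediate
15 | (E)-pent-2-enal | CC/C=C/C=O | starting material
16 | rac-(E)-hept-4-en-3-ol | CC/C=C/C(O)CC | intermediate
17 | (R,E)-hept-4-en-3-ol | CC[C@@H](O)/C=C/CC | intermediate
18 | triethyl orthoacetate | CCOC(C)(OCC)OCC | starting material
19 | (3R,4E)-3-[(1-ethoxyethenyl)oxy]hept-4-ene | C=C(OCC)O[C@H](CC)/C=C/CC | intermediate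
20 | ethyl (3R,4E)-3-ethylhept-4-enoate | CC/C=C/[C@H](CC)CC(=O)OCC | intermediate
21 | (3R,4E)-3-ethylhept-4-enal | CC/C=C/[C@H](CC)CC=O | intermediate
22 | (4R,5E)-4-ethyloct-5-en-1-yne | CC/C=C/[C@H](CC)CC#C | intermediate
23 | [(1E,4R,5E)-4-ethyl-2-methylocta-1,5-dien-1-yl]dimethylalane | CC/C=C/[C@H](CC)C/C(C)=C/[Al](C)C | intermediate
24 | (1E,4R,5E)-4-ethyl-1-iodo-2-methylocta-1,5-diene | CC/C=C/[C@H](CC)C/C(C)=C/I | intermediate
25 | [(1E,4R,5E)-4-ethyl-2-methylocta-1,5-dien-1-yl]lithium | CC/C=C/[C@H](CC)C/C(C)=C/[Li] | intermediate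
26 | [(1E,4R,5E)-4-ethyl-2-methylocta-1,5-dien-1-yl]trimethylsilane | CC/C=C/[C@H](CC)C/C(C)=C/[Si](C)(C)C | intermediate
27 | methyl 2-[(3S,4R,6S)-4,6-diethyl-6-[(1E,4R,5E)-4-ethyl-2-methylocta-1,5-dien-1-yl]-1,2-dioxan-3-yl]acetate | CC/C=C/[C@H](CC)C/C(C)=C/[C@]1(CC)C[C@@H](CC)[C@H](CC(=O)OC)OO1 | target

**Totals**

Total step count: 16. Longest linear sequence: 9 steps (steps 1, 3–9 and 16, from (E)-but-2-enal).

**Steps most likely to fail**

1. Step 16. The peroxycarbenium ion may rearrange (carbon-to-oxygen shift with O–O cleavage) or lose a proton before the moderately nucleophilic vinylsilane captures it, and facial discrimination at C6 may be incomplete. The fallback uses known reaction types only, sets out from 12 and 24 and comes back at 27. Iodide 24 is converted with t-BuLi and CeCl3 into the alkenylcerium reagent, which adds to the ketone of 12 to give methyl (2E,4R,7E,10R,11E)-4,6,10-triethyl-6-hydroxy-8-methyltetradeca-2,7,11-trienoate F1 as both C6 epimers. Acid-catalysed perhydrolysis (50% H2O2, cat. H2SO4, Et2O, 0 °C) through the allyl cation gives the tertiary allylic hydroperoxide methyl (2E,4R,7E,10R,11E)-4,6,10-triethyl-6-hydroperoxy-8-methyltetradeca-2,7,11-trienoate F2. Et2NH in CF3CH2OH then closes the dioxane by oxa-Michael addition to give 27 together with its C6 epimer, to be separated by chromatography. This gives up stereocontrol at C6 in exchange for precedent.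

2. Step 9. Facial selectivity of the conjugate addition on the (E)-enoate may be poor, so that much 3,4-cis isomer forms, or the ring may reopen by retro-Michael reaction during isolation. The fallback sets out from 12 and comes back at 14. Ozonolysis of the enoate C=C of 12 (O3, CH2Cl2, −78 °C; PPh3) gives (2R)-2-ethyl-4-oxohexanal F3. Still–Gennari olefination gives methyl (2Z,4R)-4-ethyl-6-oxooct-2-enoate F4. Perketalisation as in step 8 gives methyl (2Z,4R)-4-ethyl-6-hydroperoxy-6-methoxyoct-2-enoate F5. Its amine-catalysed cyclisation should be governed by 1,3-allylic strain: the C4 hydrogen must eclipse the (Z)-ester, so the tethered hydroperoxide adds from the face that gives 3,4-trans 14 under kinetic control.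

3. Step 4. Facial discrimination in the radical addition may be insufficient (cis-oxolane, which ends as the enantiomer of 12), and 6-exo closure onto the allyl group or direct reduction of the first radical may compete. The fallback forms C4–C5 without a tether, sets out from 15 and comes back at 12. NaBH4 reduces 15 to (E)-pent-2-en-1-ol F6, which ClCO2Me and pyridine convert to methyl (E)-pent-2-en-1-yl carbonate F7. Iridium-catalysed branch-selective asymmetric allylic alkylation with 2-(trimethylsilyloxy)but-1-ene ([Ir(cod)Cl]2, chiral phosphoramidite ligand of the sense that gives the (R)-product, CsF, ZnF2) gives (R)-5-ethylhept-6-en-3-one F8. Cross-metathesis with methyl acrylate (second-generation Hoveyda–Grubbs catalyst) gives 12.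

**Further compounds**

F1 | step 16 | methyl (2E,4R,7E,10R,11E)-4,6,10-triethyl-6-hydroxy-8-methyltetradeca-2,7,11-trienoate (both C6 epimers) | CC/C=C/[C@H](CC)C/C(C)=C/C(O)(CC)C[C@@H](CC)/C=C/C(=O)OC
F2 | step 16 | methyl (2E,4R,7E,10R,11E)-4,6,10-triethyl-6-hydroperoxy-8-methyltetradeca-2,7,11-trienoate (both C6 epimers) | CC/C=C/[C@H](CC)C/C(C)=C/C(OO)(CC)C[C@@H](CC)/C=C/C(=O)OC
F3 | step 9 | (2R)-2-ethyl-4-oxohexanal | CCC(=O)C[C@@H](CC)C=O
F4 | step 9 | methyl (2Z,4R)-4-ethyl-6-oxooct-2-enoate | CCC(=O)C[C@@H](CC)/C=C\C(=O)OC
F5 | step 9 | methyl (2Z,4R)-4-ethyl-6-hydroperoxy-6-methoxyoct-2-enoate (both C6 epimers) | CCC(OC)(OO)C[C@@H](CC)/C=C\C(=O)OC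
F6 | step 4 | (E)-pent-2-en-1-ol | CC/C=C/CO
F7 | step 4 | methyl (E)-pent-2-en-1-yl carbonate | CC/C=C/COC(=O)OC
F8 | step 4 | (R)-5-ethylhept-6-en-3-one | CCC(=O)C[C@@H](CC)C=C
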